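**Plan** (skeleton numbering: bicyclo[5.3.0]dec‑3‑ene; C1 quaternary C–Me, C2/C6 angelate carbons, C7 ring‑fusion CH, C8 C(OH)iPr, C9 CH2, C10 CHOH)
- Retrosynthesis cuts, in order: the two angelate C–O bonds; the C10 carbinol (from a ketone); C3=C4 (ring‑closing metathesis); C5–C6 (methallyl addition to a γ‑lactone); then C9–C10 and C7–C8 together (formal [3+2] of a donor–acceptor cyclopropane with a silyl enol ether); finally the cyclopropane (intramolecular cyclopropanation of an allylic diazoacetate).
- Forward ring order: cyclopropane‑fused γ‑lactone 9 → cyclopentane (key step) → cycloheptene (RCM).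
- Enabling feature: in 3‑oxabicyclo[3.1.0]hexan‑2‑one 9 the cyclopropane bond C1–C6 lies between a donor (ONAP on C6) and an acceptor (lactone C=O on C1). Strain‑release heterolysis gives a regiodefined oxocarbenium/enolate 1,3‑dipole; the lactone is a temporary ring that forces the cis ring fusion and carries the future C2–O and C6=O.
- Stereochemistry: C2 from (R)‑pent‑1‑en‑4‑yn‑3‑ol (Sharpless kinetic resolution); C1 by A(1,3)‑controlled cyclopropanation; C7 by the lactone tether; C8 by a tin‑chelated aldol closure; C6 and C10 by hydroxyl‑directed reductions relayed from the C8 hydroxyl.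

Key step: step 7

Remark: the ONAP‑bearing carbon formed in step 7 (later C10) is not controlled there; compounds 13–17 and 20–21 are drawn without configuration at that carbon, and it is set in step 14.
Remark: 15 is an anomeric mixture and 16 may exist as its transannular hemiketal; both equilibrate under the conditions of the following step.

Step 1
Reactants: 1 (±)-pent-1-en-4-yn-3-ol
Product: 2 (R)-pent-1-en-4-yn-3-ol
Conditions: Ti(OiPr)4 (cat.), D‑(−)‑DIPT, t‑BuOOH (0.6 equiv), 4 Å MS, CH2Cl2, −20 °C; recover unreacted alcohol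
Reagents that add atoms: none
Why: Sharpless kinetic resolution of a 1‑alken‑3‑ol; with D‑(−)‑tartrate the (S)‑enantiomer is epoxidised at its vinyl group while the (R)‑alcohol, which carries the future C2 configuration, should remain (the alkyne is inert).

Step 2
Reactants: 2 (R)-pent-1-en-4-yn-3-ol
Product: 4 (R,Z)-1-iodo-2-methylpenta-1,4-dien-3-ol, via alkenylmagnesium alkoxide 3 (not isolated)
Conditions: MeMgBr (3 equiv), CuI (10 mol %), THF/Et2O, −10 °C → rt; then I2, −50 → 0 °C
Reagents that add atoms: methylmagnesium bromide C[Mg]Br; iodine II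
Why: alkoxide‑directed Cu‑catalysed anti‑carbomagnesiation of a propargylic alcohol puts methyl on the proximal alkyne carbon and magnesium cis to the carbinol (five‑membered chelate), and iodinolysis with retention should give the Z‑iodide without touching the carbinol centre.

Step 3
Reactants: 4 (R,Z)-1-iodo-2-methylpenta-1,4-dien-3-ol; 5 naphthalen-2-ylmethanol (3 equiv)
Product: 6 (R,Z)-2-methyl-1-(naphthalen-2-ylmethoxy)penta-1,4-dien-3-ol
Conditions: CuI (10 mol %), 3,4,7,8‑tetramethyl‑1,10‑phenanthroline (20 mol %), Cs2CO3, toluene, 80 °C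
Reagents that add atoms: none
Why: Cu‑catalysed Ullmann‑type C–O coupling of an alkenyl iodide with a primary alcohol proceeds with retention of alkene geometry, and the primary benzylic alcohol in excess should outcompete the hindered secondary hydroxyl, giving the Z‑enol ether (ONAP cis to the carbinol carbon).

Step 4
Reactants: 6 (R,Z)-2-methyl-1-(naphthalen-2-ylmethoxy)penta-1,4-dien-3-ol
Product: 8 (R,Z)-2-methyl-1-(naphthalen-2-ylmethoxy)penta-1,4-dien-3-yl diazoacetate, via bromoacetate 7 (not isolated)
Conditions: BrCH2COBr, NaHCO3, MeCN, 0 °C; then TsNHNHTs, DBU, THF, 0 °C; rapid filtration through Et3N‑deactivated silica, used at once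
Reagents that add atoms: bromoacetyl bromide BrCC(=O)Br; N,N'-ditosylhydrazine Cc1ccc(cc1)S(=O)(=O)NNS(=O)(=O)c1ccc(C)cc1
Why: O‑acylation followed by N‑alkylation of ditosylhydrazine and double sulfinate elimination is a standard diazoacetate synthesis that runs under basic conditions throughout, which the ionisation‑prone allylic ester needs.

Step 5
Reactants: 8 (R,Z)-2-methyl-1-(naphthalen-2-ylmethoxy)penta-1,4-dien-3-yl diazoacetate
Product: 9 (4R)-5-methyl-6-(naphthalen-2-ylmethoxy)-4-vinyl-3-oxabicyclo[3.1.0]hexan-2-one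
Conditions: Rh2(OAc)4 (1 mol %), CH2Cl2, rt, slow addition of 8
Reagents that add atoms: none
Why: intramolecular Rh‑carbene cyclopropanation of an allylic diazoacetate should take the electron‑rich enol ether alkene over the vinyl group; A(1,3) strain with the cis‑ONAP group holds the carbinol H in the alkene plane, so the tethered carbene adds to the face that leaves vinyl exo (cis to 5‑Me), and stereospecific syn addition places ONAP endo on C6, setting C1 and C5 relative to C4.

Step 6
Reactants: 10 3-methylbutan-2-one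
Product: 11 3-methyl-2-(trimethylsilyloxy)but-1-ene
Conditions: LDA, THF, −78 °C; TMSCl, −78 °C → rt; distil
Reagents that add atoms: chlorotrimethylsilane C[Si](C)(C)Cl
Why: kinetic deprotonation at the methyl group and O‑silylation is the standard route to the less substituted silyl enol ether.

Step 7
Reactants: 9 (4R)-5-methyl-6-(naphthalen-2-ylmethoxy)-4-vinyl-3-oxabicyclo[3.1.0]hexan-2-one; 11 3-methyl-2-(trimethylsilyloxy)but-1-ene (2.5 equiv)
Product: 14 8-hydroxy-8-isopropyl-5-methyl-6-(naphthalen-2-ylmethoxy)-4-vinyl-3-oxabicyclo[3.3.0]octan-2-one, via oxocarbenium tin enolate 12 (not isolated), via keto tin enolate 13 (not isolated)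
Conditions: SnCl4 (1.2 equiv), CH2Cl2, −78 → −40 °C; sat. NaHCO3; then citric acid, MeOH (cleaves any tertiary TMS ether)
Reagents that add atoms: none
Why: SnCl4 bound to the lactone carbonyl triggers strain‑releasing heterolysis of the push–pull bond C1–C6 of 9 to ion pair 12, the CH2 terminus of 11 adds to the oxocarbenium carbon (first bond) with loss of Me3SiCl to give 13, and the tin lactone enolate then adds to the new isopropyl ketone (second bond). The closest known reaction type is the Lewis‑acid‑mediated formal [3+2] cycloaddition of 2‑alkoxycyclopropyl carbonyl compounds (donor–acceptor cyclopropanes) with enol silyl ethers. The cyclopentane closes by a 5‑(enolexo)‑exo‑trig intramolecular aldol. The quaternary carbon is untouched and relays its configuration; the ring‑fusion CH can only form cis because the enolate is held in the γ‑lactone; the carbinol carbon is set by a closed tin‑chelated transition state (and by reversible aldol under chelation) that puts the oxygen syn to the lactone carbonyl and the isopropyl group on the convex face; the ONAP carbon is not controlled and is reset in steps 12–14. The step needs cleavage of C1–C6 only (the one ring bond flanked by both donor and acceptor), attack by the silyl enol ether in preference to the pendant vinyl group, and a regiodefined enolate, which ring opening generates without any competing enolisation.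

Step 8
Reactants: 14 8-hydroxy-8-isopropyl-5-methyl-6-(naphthalen-2-ylmethoxy)-4-vinyl-3-oxabicyclo[3.3.0]octan-2-one
Product: 15 8-isopropyl-5-methyl-2-(2-methylallyl)-6-(naphthalen-2-ylmethoxy)-4-vinyl-3-oxabicyclo[3.3.0]octane-2,8-diol
Conditions: 2‑methylallylmagnesium chloride (2.5 equiv), THF, −78 °C; quench at −78 °C with sat. NH4Cl
Reagents that add atoms: 2-methylallylmagnesium chloride C=C(C)C[Mg]Cl
Why: mono‑addition of an allyl‑type Grignard reagent to a γ‑lactone at −78 °C stops at the magnesium lactolate (the first equivalent deprotonates the tertiary alcohol), and the cold quench should avoid double addition, retro‑aldol and conjugation of the β,γ‑alkene.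

Step 9
Reactants: 15 8-isopropyl-5-methyl-2-(2-methylallyl)-6-(naphthalen-2-ylmethoxy)-4-vinyl-3-oxabicyclo[3.3.0]octane-2,8-diol
Product: 16 2,8-dihydroxy-8-isopropyl-1,4-dimethyl-10-(naphthalen-2-ylmethoxy)bicyclo[5.3.0]dec-3-en-6-one
Conditions: Grubbs II catalyst (5–10 mol %), CH2Cl2, 40 °C
Reagents that add atoms: none
Why: ring‑closing metathesis between the vinyl group and the 1,1‑disubstituted methallyl alkene (through the open hydroxy ketone or the cis lactol) should give the trisubstituted cycloheptene with loss of ethylene.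

Step 10
Reactants: 16 2,8-dihydroxy-8-isopropyl-1,4-dimethyl-10-(naphthalen-2-ylmethoxy)bicyclo[5.3.0]dec-3-en-6-one
Product: 17 8-isopropyl-1,4-dimethyl-10-(naphthalen-2-ylmethoxy)bicyclo[5.3.0]dec-3-ene-2,6,8-triol
Conditions: Me4NBH(OAc)3, MeCN/AcOH 1:1, −30 → 0 °C
Reagents that add atoms: none
Why: Evans–Saksena hydroxyl‑directed reduction, in which the tertiary C8 alkoxyborohydride delivers hydride to the C6 ketone through a chair transition state with the ring CH2 equatorial, should give the 1,3‑anti diol, i.e. C6–OH on the face of H‑7.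

Step 11
Reactants: 17 8-isopropyl-1,4-dimethyl-10-(naphthalen-2-ylmethoxy)bicyclo[5.3.0]dec-3-ene-2,6,8-triol; 18 angelic acid (6 equiv)
Product: 20 2,6-bis(angeloyloxy)-8-isopropyl-1,4-dimethyl-10-(naphthalen-2-ylmethoxy)bicyclo[5.3.0]dec-3-en-8-ol, via mixed anhydride 19 (not isolated)
Conditions: 18, 2,4,6‑trichlorobenzoyl chloride, Et3N, toluene, rt; then 17, 75 °C
Reagents that add atoms: none
Why: Yamaguchi mixed‑anhydride acylation run without DMAP is the established way to transfer an angeloyl group without Z→E isomerisation; the two secondary alcohols should react and the tertiary alcohol should not.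

Step 12
Reactants: 20 2,6-bis(angeloyloxy)-8-isopropyl-1,4-dimethyl-10-(naphthalen-2-ylmethoxy)bicyclo[5.3.0]dec-3-en-8-ol
Product: 21 2,6-bis(angeloyloxy)-8-isopropyl-1,4-dimethylbicyclo[5.3.0]dec-3-ene-8,10-diol
Conditions: DDQ, CH2Cl2/pH 7 buffer, 0 °C → rt
Reagents that add atoms: none
Why: oxidative cleavage of a 2‑naphthylmethyl ether by DDQ is selective for the electron‑rich arylmethyl group and should leave the angelates, the ring alkene and the tertiary alcohol alone.

Step 13
Reactants: 21 2,6-bis(angeloyloxy)-8-isopropyl-1,4-dimethylbicyclo[5.3.0]dec-3-ene-8,10-diol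
Product: 22 2,6-bis(angeloyloxy)-8-hydroxy-8-isopropyl-1,4-dimethylbicyclo[5.3.0]dec-3-en-10-one
Conditions: Dess–Martin periodinane, NaHCO3, CH2Cl2, 0 °C → rt
Reagents that add atoms: none
Why: buffered Dess–Martin oxidation of the only secondary alcohol converges both C10 epimers on one ketone; the adjacent quaternary carbon has no α‑H, so the β‑acyloxy group cannot eliminate.

Step 14
Reactants: 22 2,6-bis(angeloyloxy)-8-hydroxy-8-isopropyl-1,4-dimethylbicyclo[5.3.0]dec-3-en-10-one
Product: 23 target, (2R)-2,6-bis(angeloyloxy)-8-isopropyl-1,4-dimethylbicyclo[5.3.0]dec-3-ene-8,10-diol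
Conditions: Me4NBH(OAc)3, MeCN/AcOH 1:1, −30 °C
Reagents that add atoms: none
Why: Evans–Saksena reduction of a cyclic β‑hydroxy ketone; the C8 hydroxyl on the same cyclopentane can only deliver hydride to the face it occupies, which should give the trans‑1,3‑diol with C10–OH on the face of the angular methyl, and the reagent does not reduce the esters.

**Compound list**
1 | (±)-pent-1-en-4-yn-3-ol | C=CC(O)C#C | starting material
2 | (R)-pent-1-en-4-yn-3-ol | C=C[C@@H](O)C#C | intermediate
3 | alkenylmagnesium alkoxide from anti-carbomagnesiation of 2 (drawn unchelated) | C=C[C@@H](O[Mg]Br)/C(C)=C\[Mg]Br | intermediate (not isolated)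
4 | (R,Z)-1-iodo-2-methylpenta-1,4-dien-3-ol (I cis to the carbinol carbon) | C=C[C@@H](O)/C(C)=C\I | intermediate
5 | naphthalen-2-ylmethanol | OCc1ccc2ccccc2c1 | starting material
6 | (R,Z)-2-methyl-1-(naphthalen-2-ylmethoxy)penta-1,4-dien-3-ol | C=C[C@@H](O)/C(C)=C\OCc1ccc2ccccc2c1 | intermediate
7 | bromoacetate of 6 | C=C[C@@H](OC(=O)CBr)/C(C)=C\OCc1ccc2ccccc2c1 | intermediate (not isolated)
8 | diazoacetate of 6 | C=C[C@@H](OC(=O)C=[N+]=[N-])/C(C)=C\OCc1ccc2ccccc2c1 | intermediate
9 | (4R)-5-methyl-6-(naphthalen-2-ylmethoxy)-4-vinyl-3-oxabicyclo[3.1.0]hexan-2-one; vinyl exo (cis to 5-Me, trans to C6), ONAP endo (cis to C4) | O=C1O[C@H](C=C)[C@@]2(C)[C@@H](OCc3ccc4ccccc4c3)[C@@H]12 | intermediate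
10 | 3-methylbutan-2-one | CC(=O)C(C)C | starting material
11 | 3-methyl-2-(trimethylsilyloxy)but-1-ene | C=C(O[Si](C)(C)C)C(C)C | intermediate
12 | ring-opened oxocarbenium/lactone enolate ion pair (tin omitted) | [O-]C1=C[C@](C)(C=[O+]Cc2ccc3ccccc3c2)[C@@H](C=C)O1 | intermediate (not isolated)
13 | β-alkoxy ketone/lactone enolate after the first C–C bond (tin omitted; ONAP carbon undefined) | [O-]C1=C[C@](C)(C(OCc2ccc3ccccc3c2)CC(=O)C(C)C)[C@@H](C=C)O1 | intermediate (not isolated)
14 | cis-fused 8-hydroxy-8-isopropyl-5-methyl-6-(naphthalen-2-ylmethoxy)-4-vinyl-3-oxabicyclo[3.3.0]octan-2-one; vinyl cis to 5-Me, 8-OH cis to the C1–C2 bond, iPr cis to H-1, C6 undefined | O=C1O[C@H](C=C)[C@@]2(C)C(OCc3ccc4ccccc4c3)C[C@](O)(C(C)C)[C@@H]12 | intermediate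
15 | lactol from 14, 2-(2-methylallyl)-3-oxabicyclo[3.3.0]octane-2,8-diol (anomeric mixture; C6 undefined) | OC1(CC(C)=C)O[C@H](C=C)[C@@]2(C)C(OCc3ccc4ccccc4c3)C[C@](O)(C(C)C)[C@@H]12 | intermediate
16 | cis-fused 2,8-dihydroxy-8-isopropyl-1,4-dimethyl-10-(naphthalen-2-ylmethoxy)bicyclo[5.3.0]dec-3-en-6-one (C10 undefined) | O=C1CC(C)=C[C@@H](O)[C@@]2(C)C(OCc3ccc4ccccc4c3)C[C@](O)(C(C)C)[C@@H]12 | intermediate
17 | 8-isopropyl-1,4-dimethyl-10-(naphthalen-2-ylmethoxy)bicyclo[5.3.0]dec-3-ene-2,6,8-triol; 6-OH cis to H-7 (C10 undefined) | O[C@@H]1CC(C)=C[C@@H](O)[C@@]2(C)C(OCc3ccc4ccccc4c3)C[C@](O)(C(C)C)[C@@H]12 | intermediate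
18 | angelic acid, (Z)-2-methylbut-2-enoic acid | C/C=C(/C)C(=O)O | starting material
19 | angelic 2,4,6-trichlorobenzoic anhydride | C/C=C(/C)C(=O)OC(=O)c1c(Cl)cc(Cl)cc1Cl | intermediate (not isolated)
20 | 2,6-di-O-angeloyl 10-O-(2-naphthylmethyl) ether of the tetrol (C10 undefined) | C/C=C(/C)C(=O)O[C@@H]1CC(C)=C[C@@H](OC(=O)/C(C)=C\C)[C@@]2(C)C(OCc3ccc4ccccc4c3)C[C@](O)(C(C)C)[C@@H]12 | intermediate
21 | 2,6-di-O-angeloyl tetrol, C10 epimer(s) | C/C=C(/C)C(=O)O[C@@H]1CC(C)=C[C@@H](OC(=O)/C(C)=C\C)[C@@]2(C)C(O)C[C@](O)(C(C)C)[C@@H]12 | intermediate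
22 | 2,6-bis(angeloyloxy)-8-hydroxy-8-isopropyl-1,4-dimethylbicyclo[5.3.0]dec-3-en-10-one | C/C=C(/C)C(=O)O[C@@H]1CC(C)=C[C@@H](OC(=O)/C(C)=C\C)[C@@]2(C)C(=O)C[C@](O)(C(C)C)[C@@H]12 | intermediate
23 | CNP0249167.1 | C/C=C(/C)C(=O)O[C@@H]1CC(C)=C[C@@H](OC(=O)/C(C)=C\C)[C@@]2(C)[C@H](O)C[C@](O)(C(C)C)[C@@H]12 | target

**Step count:** 14 steps in total. Longest linear sequence: 13 steps (1–5, 7–14); step 6 is a one‑step branch.

**Steps most likely to fail**

Step 7. The ring‑opened ion pair may oligomerise, the Lewis acid may ionise the allylic (and cyclopropylcarbinyl) lactone C–O bond before the cyclopropane opens, or facial control in the aldol closure may be incomplete. The fallback reverses the order of ring construction, so that the annulation is run on a 2‑alkoxycyclopropyl ketone, a stronger acceptor with no lactone leaving group. It sets out from 9: 2‑methylallylmagnesium chloride at −78 °C gives cyclopropyl lactol F1, ring‑closing metathesis (Grubbs II) gives bicyclo[5.1.0]octenone hydroxy ketone F2, and TESOTf/2,6‑lutidine gives its triethylsilyl ether F3. The SnCl4‑mediated [3+2] with 11 on F3, followed by an acidic work‑up that removes the silyl group, comes back to the route at 16.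

Step 4. The doubly allylic, alkoxy‑activated ester may be lost by ionisation or allylic transposition under HBr/bromide during bromoacetylation, or be degraded by DBU. The fallback builds the diazo ester by diazo transfer, avoiding acyl halide and bromide. It sets out from 6: diketene with catalytic DMAP and Et3N in THF at −20 °C gives acetoacetate F4, Regitz diazo transfer (p‑acetamidobenzenesulfonyl azide, Et3N, MeCN) gives diazoacetoacetate F5, and deacetylation with aqueous LiOH comes back to the route at 8.

Step 11. Acylation of the two hindered secondary alcohols may be slow, and the angelate may isomerise Z→E to tiglate under forcing conditions. The fallback builds the Z‑alkenes on the molecule instead of transferring them. It sets out from 17: both secondary hydroxyls are esterified with 2‑[bis(2,2,2‑trifluoroethoxy)phosphoryl]propanoic acid (DCC, DMAP, CH2Cl2) to give bis‑phosphonate F6, and a double Still–Gennari olefination with acetaldehyde (KHMDS, 18‑crown‑6, THF, −78 °C) comes back to the route at 20.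

**Further compounds**
F1 | step 7 | cyclopropyl lactol, 5-methyl-2-(2-methylallyl)-6-(naphthalen-2-ylmethoxy)-4-vinyl-3-oxabicyclo[3.1.0]hexan-2-ol | OC1(CC(C)=C)O[C@H](C=C)[C@@]2(C)[C@@H](OCc3ccc4ccccc4c3)[C@@H]12
F2 | step 7 | 2-hydroxy-1,4-dimethyl-8-(naphthalen-2-ylmethoxy)bicyclo[5.1.0]oct-3-en-6-one | O=C1CC(C)=C[C@@H](O)[C@@]2(C)[C@@H](OCc3ccc4ccccc4c3)[C@@H]12
F3 | step 7 | triethylsilyl ether of F2 | O=C1CC(C)=C[C@@H](O[Si](CC)(CC)CC)[C@@]2(C)[C@@H](OCc3ccc4ccccc4c3)[C@@H]12
F4 | step 4 | acetoacetate of 6 | C=C[C@@H](OC(=O)CC(C)=O)/C(C)=C\OCc1ccc2ccccc2c1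
F5 | step 4 | 2-diazoacetoacetate of 6 | C=C[C@@H](OC(=O)C(=[N+]=[N-])C(C)=O)/C(C)=C\OCc1ccc2ccccc2c1
F6 | step 11 | 2,6-bis{2-[bis(2,2,2-trifluoroethoxy)phosphoryl]propanoate} of 17 | CC(C(=O)O[C@@H]1CC(C)=C[C@@H](OC(=O)C(C)P(=O)(OCC(F)(F)F)OCC(F)(F)F)[C@@]2(C)C(OCc3ccc4ccccc4c3)C[C@](O)(C(C)C)[C@@H]12)P(=O)(OCC(F)(F)F)OCC(F)(F)F
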